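**Remarks on the chemistry (assumptions)**

- The heptene chain is numbered C1 (CH2 on ring B) to C7 (methine on rings A and C). Ring A is numbered from the acyl-bearing carbon C1': 2'-OH, C3' (bonded to C7), 4'-OH, C5'-H, 6'-OMe. With this numbering the target is (3R,7R).
- "Hp" stands for the 5-[(tert-butyldimethylsilyl)oxy]-1,7-bis[4-(methoxymethoxy)phenyl]hept-2-en-1-yl group (its C1 is chain C7, its C5 is chain C3). "Hp'" is the same group with tert-butyldimethylsilyl ethers on both phenols. The descriptors are written in front each time; the C1 descriptor changes with the attached group although the spatial arrangement stays the same.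
- The sense of induction of the (R,R) diene ligand in step 8 is assumed to place the alkenyl group on the Re face of the benzylidene carbon of 10. Should a test reaction show the opposite sense, the (S,S) ligand is used and nothing else changes.

## Analysis of the target

The target (23) is an open-chain 1,7-diarylhept-5-ene whose C7 methine also carries ring A. Ring A is an acylphloroglucinol monomethyl ether with an (E)-cinnamoyl group, that is, a 2'-hydroxychalcone. C7 sits on C3' between two free hydroxyls, and the methyl ether is on the ortho oxygen remote from C7. There are two stereocentres, the C3 carbinol (R) and the C7 methine (R), which bears rings A and C, a hydrogen and the alkenyl carbon C6. They stand in a 1,5-relationship across the (E)-C5=C6 bond, too far apart for one to control the other, so each has to be set by a reagent or catalyst and the alkene geometry has to be fixed separately. The sensitive sites are the chalcone enone (Michael acceptor, flavanone closure through the 2'-hydroxyl), the C7–H bond, which is doubly benzylic and allylic (double-bond migration, acid-induced ionisation of the ring A–C7 bond), the oxidation-prone phloroglucinol ring and four free phenols. The synthesis is hard because C3' is flanked by two oxygens and carries a branched substituent, so a late union of ring A with C7 would have to control site, regiochemistry on an unsymmetrical allyl unit and configuration at once. In addition the three ring A oxygens must end up differentiated. The strategy rests on one feature: ring A with its acyl carbonyl is the Claisen-folded form of a 3,5,7-trioxo acid, and C3' is the α-carbon of that acid. The C7 unit can therefore be attached to a malonate carbon before the ring exists, and the ring is closed by forming the C1'–C2' bond.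

## Retrosynthetic reasoning

**Target 23 to acetophenone 20 and benzaldehyde 21.** The three methoxymethyl ethers and the silyl ether of chalcone 22 are removed last, so that the free polyphenol is never carried through a basic or alkylating step. Chalcone 22 is cut at the enone Cα=Cβ bond into 20 and 21. This is the only C–C bond made after ring A exists, it uses the acetyl group that the ring synthesis delivers, and it puts the most reactive function in at the end.

**Acetophenone 20 to triol 18.** The O–CH3 bond at 6'-O and the acetal O–C bond at 4'-O are cut in that order, giving 19 and then 18. The forward steps must tell three hydroxyls apart: the para oxygen is the most acidic and is capped first (19); of the two chelated ortho oxygens the one not wedged against the C7 substituent is methylated (20).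

**Triol 18 to pyrone 16 (key disconnection).** The C1'–C2' bond of ring A is cut, unfolding the arene into the triketo ester 17, which is stored as its lactone, pyrone 16. Cutting here and not at the ring A–C7 bond means that the crowded C3'–C7 bond is already present in an sp3 precursor. All six ring carbons, the three oxygens and the acetyl group arrive in one chain, and the ring closure is an intramolecular acylation by the most acidic carbon of that chain. The forward reaction has to open the lactone and fold the chain in the Claisen sense without touching C7.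

**Pyrone 16 to diacid 12 and bis(silyl enol ether) 14.** The pyrone C4–C5 bond and the lactone O1–C2 bond are cut. This returns the substituted malonic acid 12, activated in the flask as dichloride 15, and diene 14 made from acetylacetone 13. The five carbons of 14 supply ring carbons C5' and C6', the acetyl-bearing carbon and the acetyl group. Two steps from a malonate reach the precursor, and both chlorides leave as a neutral silyl chloride.

**Diacid 12 to boronate 6 and benzylidenemalonate 10.** Acid 12 comes from diester 11, which is cut at the C6–C7 bond. This is the most convergent cut of the chain: it joins the ring B half to the ring C half, creates the C7 stereocentre under catalyst control, and transfers the E geometry of the alkenylboron reagent unchanged. Acceptor 10 is the Knoevenagel product of aldehyde 8 (from 7) and dimethyl malonate 9.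

**Boronate 6 to ester 1.** The C5=C6 bond of 6 is formed by cross-metathesis of the terminal alkene 5 with a vinylboron partner. The C3–C4 bond is cut next: homoallylic alcohol 4 arises from aldehyde 3 by reagent-controlled allylboration, which sets C3. Aldehyde 3 comes from ester 1 through its protected form 2.

## Alternatives that were turned down

**Alternative 1: Danheiser benzannulation around C7.** Ring A would be disconnected into the 4-substituted 3-siloxycyclobutenone A2 and methoxyacetylene A3. On heating, A2 opens to a vinylketene, A3 adds across the ketene, the resulting cyclobutenone opens again and a 6π closure gives the resorcinol derivative A1. In A1 the three ring oxygens are already distinct (free hydroxyl, silyl ether, methyl ether), which is a real advantage over the chosen route, where two selective O-functionalisations are needed. Against it: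
- A2 must carry the C7 stereocentre on its sp3 ring carbon, and an enantioenriched cyclobutenone of this kind needs a multistep preparation of its own.
- In the vinylketene the C7–H bond is allylic to a diene, so hydrogen shifts can erode C7 at the temperature of the reaction.
- A3 is volatile and unstable.
- A1 still lacks the acyl group, which would have to be forced onto a hindered carbon between two oxygens by electrophilic acylation or metalation in the presence of acid-labile ethers and a nucleophilic alkene.

The chosen strategy forms the aryl ketone in the ring-closing event and reaches its precursor in two steps from a malonate; it pays with the late differentiation of the hydroxyls.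

**Alternative 2: siloxydiene Diels–Alder aromatisation.** Ring A would be cut into the 2-substituted 1-methoxy-1,3-bis(siloxy)diene A5 and the ynone A6. Cycloaddition followed by loss of a silyl methyl ether and aromatisation gives acetophenone A4. A4 has the acetyl group and the methyl ether in place, so no hydroxyl has to be differentiated and the end game is two steps shorter; on this point the alternative is stronger. Against it:
- A5 is a tetrasubstituted ketene acetal with a bulky secondary group at C2. The s-cis form is strained, and making it needs γ-silylation of an α-branched β-keto ester next to the C7 centre.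
- A6 is a push–pull alkyne and a poor dienophile. It is likely to react stepwise, so the regiochemistry is not secured by the mechanism.

The risk would sit in a step for which the hindered case has no close model, and the precursor is harder to make. The chosen closure uses a stable pyrone and a folding mode known for the parent system.

**Alternative 3: carbocyclisation of a 4-methoxy-2-pyrone.** Ring A would be cut at the bond between C3' and a neighbouring C–OH carbon, leading back to pyrone A8, in which the C7 unit hangs on the side-chain CH2. Base opens the lactone and the side-chain enolate attacks the ester to give the symmetric resorcinol A7. The methyl ether is present from the start, and because A7 is symmetric the later acylation has two equivalent positions and no regiochemical question; here the alternative is cleaner than the chosen route. Against it: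
- The nucleophile is the less acidic and more hindered of two CH2 groups.
- The bond formed is the crowded one to the C7-bearing carbon.
- The cinnamoyl or acetyl group must afterwards be introduced by Friedel–Crafts or Fries chemistry on a substrate with acetal and silyl ethers, an alkene and an ionisable C7–aryl bond.

The chosen strategy avoids any electrophilic acylation of ring A and uses the most acidic carbon of the chain as the nucleophile; in exchange it needs two selective O-alkylations.

Key step: step 12

## Route

**Step 1**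
Reactants: 1 methyl 3-(4-hydroxyphenyl)propanoate
Product: 2 methyl 3-[4-(methoxymethoxy)phenyl]propanoate
Conditions: MOMCl, i-Pr2NEt, CH2Cl2, 0 °C to rt
Reagents that add atoms: chloromethyl methyl ether, COCCl
Why: O-alkylation of the phenol to the methoxymethyl acetal, which is stable to hydride, organometallic and basic steps; the ester is untouched.

**Step 2**
Reactants: 2 methyl 3-[4-(methoxymethoxy)phenyl]propanoate
Product: 3 3-[4-(methoxymethoxy)phenyl]propanal
Conditions: i-Bu2AlH (1.05 equiv), CH2Cl2, −78 °C; aq. KNaC4H4O6 work-up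
Reagents that add atoms: none
Why: Partial reduction of the ester; the tetrahedral aluminium hemiacetal is stable at −78 °C and releases the aldehyde only on work-up.

**Step 3**
Reactants: 3 3-[4-(methoxymethoxy)phenyl]propanal
Product: 4 (3R)-1-[4-(methoxymethoxy)phenyl]hex-5-en-3-ol
Conditions: (−)-Ipc2BOMe, CH2=CHCH2MgBr, Et2O, 0 °C to rt; then 3, −78 °C; then NaOH, H2O2, rt
Reagents that add atoms: allylmagnesium bromide, C=CC[Mg]Br
Why: Brown asymmetric allylboration through a chair Zimmerman–Traxler transition state; the isopinocampheyl groups of the reagent made from (−)-Ipc2BOMe direct the allyl group to the Si face of the aldehyde, which sets C3 as R.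

**Step 4**
Reactants: 4 (3R)-1-[4-(methoxymethoxy)phenyl]hex-5-en-3-ol
Product: 5 tert-butyl{[(3R)-1-[4-(methoxymethoxy)phenyl]hex-5-en-3-yl]oxy}dimethylsilane
Conditions: TBSCl, imidazole, DMF, rt
Reagents that add atoms: tert-butyldimethylsilyl chloride, CC(C)(C)[Si](C)(C)Cl
Why: Standard silylation of a secondary alcohol; the silyl ether tolerates the metathesis, the aqueous base of the rhodium step, saponification and methoxide.

**Step 5**
Reactants: 5 tert-butyl{[(3R)-1-[4-(methoxymethoxy)phenyl]hex-5-en-3-yl]oxy}dimethylsilane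
Product: 6 tert-butyl{[(3R,5E)-1-[4-(methoxymethoxy)phenyl]-6-(4,4,5,5-tetramethyl-1,3,2-dioxaborolan-2-yl)hex-5-en-3-yl]oxy}dimethylsilane
Conditions: vinylboronic acid pinacol ester (3 equiv), second-generation Grubbs catalyst RuCl2(=CHPh)(PCy3)(H2IMes) (5 mol%), CH2Cl2, 40 °C
Reagents that add atoms: 4,4,5,5-tetramethyl-2-vinyl-1,3,2-dioxaborolane, C=CB1OC(C)(C)C(C)(C)O1
Why: Olefin cross-metathesis of a terminal alkene with a vinylboronate; loss of ethylene drives it and the bulky boronate should favour the E alkene under thermodynamic control.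

**Step 6**
Reactants: 7 4-hydroxybenzaldehyde
Product: 8 4-(methoxymethoxy)benzaldehyde
Conditions: MOMCl, i-Pr2NEt, CH2Cl2, 0 °C to rt
Reagents that add atoms: chloromethyl methyl ether, COCCl
Why: O-alkylation of the acidic para-formyl phenol; the aldehyde is not affected.

**Step 7**
Reactants: 8 4-(methoxymethoxy)benzaldehyde; 9 dimethyl malonate
Product: 10 dimethyl 2-[4-(methoxymethoxy)benzylidene]malonate
Conditions: piperidine (0.1 equiv), AcOH (0.1 equiv), toluene, reflux, Dean–Stark trap
Reagents that add atoms: none
Why: Knoevenagel condensation driven by azeotropic removal of water; the buffered amine salt is too weakly acidic to harm the acetal.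

**Step 8**
Reactants: 6 the (3R,5E)-alkenyl pinacol boronate; 10 dimethyl 2-[4-(methoxymethoxy)benzylidene]malonate
Product: 11 dimethyl 2-[(1S,2E,5R)-Hp]malonate
Conditions: 6 (1.5 equiv), [RhCl(C2H4)2]2 (2.5 mol%), (1R,4R)-2,5-diphenylbicyclo[2.2.2]octa-2,5-diene (5.5 mol%), aq. KOH (0.3 equiv), 1,4-dioxane/H2O 10:1, 40 °C
Reagents that add atoms: none
Why: Hayashi–Miyaura conjugate addition: hydroxide-assisted transfer of the alkenyl group from boron to rhodium, insertion of the doubly activated alkene and protonolysis of the rhodium malonate enolate. The chiral diene exposes the Re face of the benzylidene carbon, which sets C7 (S in 11 by the priority rules, the same spatial arrangement as 7R in 23); the E geometry of 6 is retained.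

**Step 9**
Reactants: 11 dimethyl 2-[(1S,2E,5R)-Hp]malonate
Product: 12 2-[(1S,2E,5R)-Hp]malonic acid
Conditions: LiOH·H2O (8 equiv), THF/MeOH/H2O 3:1:1, 40 °C; then 1 M HCl to pH 3, 0 °C
Reagents that add atoms: lithium hydroxide, [Li+].[OH-]
Why: Saponification of both esters; acetal and silyl ethers are stable to hydroxide, C7 is not acidic, and cold acidification avoids decarboxylation of the malonic acid.

**Step 10**
Reactants: 13 acetylacetone
Product: 14 (3Z)-2,4-bis(trimethylsiloxy)penta-1,3-diene
Conditions: TMSOTf (2.2 equiv), Et3N (2.5 equiv), Et2O, 0 °C to rt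
Reagents that add atoms: trimethylsilyl trifluoromethanesulfonate, C[Si](C)(C)OS(=O)(=O)C(F)(F)F
Why: Double soft enolisation and O-silylation of the 1,3-diketone; the second silylation occurs at the methyl terminus and gives the 1,3-bis(silyl enol ether).

**Step 11**
Reactants: 12 2-[(1S,2E,5R)-Hp]malonic acid; 14 (3Z)-2,4-bis(trimethylsiloxy)penta-1,3-diene
Product: 16 3-[(1R,2E,5R)-Hp]-4-hydroxy-6-(2-oxopropyl)-2H-pyran-2-one, via substituted malonyl dichloride 15 (not isolated)
Conditions: 1-chloro-N,N,2-trimethylprop-1-en-1-amine (2.2 equiv), CH2Cl2, 0 °C to rt; then 14 (1.2 equiv), −78 °C to rt; aq. citric acid work-up (pH 4)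
Reagents that add atoms: none
Why: The chloroenamine forms the acid chloride under neutral conditions. In an Effenberger-type pyrone synthesis the terminal carbon of 14 is acylated by one acid chloride and the enol oxygen of the new 1,3-diketone closes the lactone on the second. Both chlorides leave as Me3SiCl, so no HCl is set free near the acetal and silyl ethers.

**Step 12**
Reactants: 16 3-[(1R,2E,5R)-Hp]-4-hydroxy-6-(2-oxopropyl)-2H-pyran-2-one
Product: 18 1-{3-[(1R,2E,5R)-Hp]-2,4,6-trihydroxyphenyl}ethan-1-one, via ring-opened methyl 3,5,7-trioxooctanoate 17 (not isolated)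
Conditions: Mg(OMe)2 (6 equiv), MeOH, reflux; then aq. NH4Cl/1 M HCl to pH 4, 0 °C
Reagents that add atoms: none
Why: Mg(OMe)2 first forms the magnesium salts of the 4-hydroxyl and of the side-chain CH2; methoxide then adds to the lactone carbonyl and the ring opens to the magnesium chelate of triketo ester 17. In 17 the CH2 between the C5 and C7 ketones is the most acidic carbon, and its enolate attacks the ester carbonyl in a Claisen (Dieckmann-type) acylation; methoxide leaves and the cyclohexane-1,3,5-trione enolises to the phloroglucinol, which pulls all preceding equilibria forward. The closest known reaction type is the conversion of 6-(2-oxoalkyl)-4-hydroxy-2-pyrones and of 3,5,7-trioxo esters into acylphloroglucinols with Mg(OMe)2 in methanol. Ring A is the only ring closed and the closure is 6-exo-trig. No stereocentre is formed; C7 is not α to any carbonyl of 16, 17 or 18 and cannot epimerise, and the acetal and silyl ethers are inert to methoxide. The selectivity needed is Claisen over aldol folding: the aldol of the ester α-carbon onto the methyl ketone would give a quaternary carbon carrying the C7 unit and cannot aromatise, so it stays reversible. Chelation of the 3,5-diketone unit to magnesium holds the chain folded with the nucleophilic carbon next to the ester and keeps the terminal methyl group from competing.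

**Step 13**
Reactants: 18 1-{3-[(1R,2E,5R)-Hp]-2,4,6-trihydroxyphenyl}ethan-1-one
Product: 19 1-{3-[(1R,2E,5R)-Hp]-2,6-dihydroxy-4-(methoxymethoxy)phenyl}ethan-1-one
Conditions: MOMCl (1.05 equiv), i-Pr2NEt (1.2 equiv), CH2Cl2, −20 to 0 °C
Reagents that add atoms: chloromethyl methyl ether, COCCl
Why: Chemoselective O-alkylation: the 4'-hydroxyl is para to the acyl group and not hydrogen-bonded, hence the most acidic, so with one equivalent of a small electrophile its phenoxide should react before the two ortho hydroxyls that share the hydrogen bond to the carbonyl.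

**Step 14**
Reactants: 19 1-{3-[(1R,2E,5R)-Hp]-2,6-dihydroxy-4-(methoxymethoxy)phenyl}ethan-1-one
Product: 20 1-{3-[(1R,2E,5R)-Hp]-2-hydroxy-6-methoxy-4-(methoxymethoxy)phenyl}ethan-1-one
Conditions: MeI (1.2 equiv), K2CO3 (1.5 equiv), acetone, rt
Reagents that add atoms: iodomethane, CI
Why: Williamson methylation of the 6'-phenoxide: the 2'-oxygen is wedged between the acetyl group and the C7 substituent and is the one held in the hydrogen bond, so the open 6'-oxygen should react; after that the remaining chelated 2'-hydroxyl is inert to MeI at room temperature.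

**Step 15**
Reactants: 20 1-{3-[(1R,2E,5R)-Hp]-2-hydroxy-6-methoxy-4-(methoxymethoxy)phenyl}ethan-1-one; 21 benzaldehyde
Product: 22 (2E)-1-{3-[(1R,2E,5R)-Hp]-2-hydroxy-6-methoxy-4-(methoxymethoxy)phenyl}-3-phenylprop-2-en-1-one
Conditions: KOH (50% aq.), EtOH, rt
Reagents that add atoms: none
Why: Claisen–Schmidt condensation of the methyl ketone with a non-enolisable aldehyde; dehydration gives the conjugated E enone. C7 is meta to the acyl carbon and not acidified, and the 2'-phenoxide suppresses flavanone closure in base.

**Step 16**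
Reactants: 22 (2E)-1-{3-[(1R,2E,5R)-Hp]-2-hydroxy-6-methoxy-4-(methoxymethoxy)phenyl}-3-phenylprop-2-en-1-one
Product: 23 (2E)-1-{2,4-dihydroxy-3-[(1R,2E,5R)-5-hydroxy-1,7-bis(4-hydroxyphenyl)hept-2-en-1-yl]-6-methoxyphenyl}-3-phenylprop-2-en-1-one
Conditions: 3 M aq. HCl/MeOH 1:5, rt to 40 °C
Reagents that add atoms: none
Why: Acid-catalysed acetal exchange removes the three methoxymethyl ethers and solvolysis removes the silyl ether in one operation; the temperature is kept low so that the 2'-hydroxychalcone does not isomerise to the flavanone and the ring A–C7 bond does not ionise.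

## Compound list

1 | methyl 3-(4-hydroxyphenyl)propanoate | COC(=O)CCc1ccc(O)cc1 | starting material
2 | methyl 3-[4-(methoxymethoxy)phenyl]propanoate | COC(=O)CCc1ccc(OCOC)cc1 | intermediate
3 | 3-[4-(methoxymethoxy)phenyl]propanal | O=CCCc1ccc(OCOC)cc1 | intermediate
4 | (3R)-1-[4-(methoxymethoxy)phenyl]hex-5-en-3-ol | C=CC[C@H](O)CCc1ccc(OCOC)cc1 | intermediate
5 | tert-butyl{[(3R)-1-[4-(methoxymethoxy)phenyl]hex-5-en-3-yl]oxy}dimethylsilane | C=CC[C@H](O[Si](C)(C)C(C)(C)C)CCc1ccc(OCOC)cc1 | intermediate
6 | tert-butyl{[(3R,5E)-1-[4-(methoxymethoxy)phenyl]-6-(4,4,5,5-tetramethyl-1,3,2-dioxaborolan-2-yl)hex-5-en-3-yl]oxy}dimethylsilane | CC1(C)OB(/C=C/C[C@H](O[Si](C)(C)C(C)(C)C)CCc2ccc(OCOC)cc2)OC1(C)C | intermediate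
7 | 4-hydroxybenzaldehyde | O=Cc1ccc(O)cc1 | starting material
8 | 4-(methoxymethoxy)benzaldehyde | COCOc1ccc(C=O)cc1 | intermediate
9 | dimethyl malonate | COC(=O)CC(=O)OC | starting material
10 | dimethyl 2-[4-(methoxymethoxy)benzylidene]malonate | COCOc1ccc(C=C(C(=O)OC)C(=O)OC)cc1 | intermediate
11 | dimethyl 2-[(1S,2E,5R)-5-[(tert-butyldimethylsilyl)oxy]-1,7-bis[4-(methoxymethoxy)phenyl]hept-2-en-1-yl]malonate | COC(=O)C(C(=O)OC)[C@H](/C=C/C[C@H](O[Si](C)(C)C(C)(C)C)CCc1ccc(OCOC)cc1)c1ccc(OCOC)cc1 | intermediate
12 | 2-[(1S,2E,5R)-5-[(tert-butyldimethylsilyl)oxy]-1,7-bis[4-(methoxymethoxy)phenyl]hept-2-en-1-yl]malonic acid | OC(=O)C(C(=O)O)[C@H](/C=C/C[C@H](O[Si](C)(C)C(C)(C)C)CCc1ccc(OCOC)cc1)c1ccc(OCOC)cc1 | intermediate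
13 | acetylacetone (pentane-2,4-dione) | CC(=O)CC(C)=O | starting material
14 | (3Z)-2,4-bis(trimethylsiloxy)penta-1,3-diene | C=C(O[Si](C)(C)C)/C=C(/C)O[Si](C)(C)C | intermediate
15 | 2-[(1S,2E,5R)-5-[(tert-butyldimethylsilyl)oxy]-1,7-bis[4-(methoxymethoxy)phenyl]hept-2-en-1-yl]malonyl dichloride (not isolated) | O=C(Cl)C(C(=O)Cl)[C@H](/C=C/C[C@H](O[Si](C)(C)C(C)(C)C)CCc1ccc(OCOC)cc1)c1ccc(OCOC)cc1 | intermediate
16 | 3-[(1R,2E,5R)-5-[(tert-butyldimethylsilyl)oxy]-1,7-bis[4-(methoxymethoxy)phenyl]hept-2-en-1-yl]-4-hydroxy-6-(2-oxopropyl)-2H-pyran-2-one | CC(=O)CC1=CC(O)=C([C@H](/C=C/C[C@H](O[Si](C)(C)C(C)(C)C)CCc2ccc(OCOC)cc2)c2ccc(OCOC)cc2)C(=O)O1 | intermediate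
17 | methyl 2-[(1S,2E,5R)-5-[(tert-butyldimethylsilyl)oxy]-1,7-bis[4-(methoxymethoxy)phenyl]hept-2-en-1-yl]-3,5,7-trioxooctanoate (magnesium enolate in the flask, both C2 epimers, not isolated) | COC(=O)C(C(=O)CC(=O)CC(C)=O)[C@H](/C=C/C[C@H](O[Si](C)(C)C(C)(C)C)CCc1ccc(OCOC)cc1)c1ccc(OCOC)cc1 | intermediate
18 | 1-{3-[(1R,2E,5R)-5-[(tert-butyldimethylsilyl)oxy]-1,7-bis[4-(methoxymethoxy)phenyl]hept-2-en-1-yl]-2,4,6-trihydroxyphenyl}ethan-1-one | CC(=O)c1c(O)cc(O)c([C@H](/C=C/C[C@H](O[Si](C)(C)C(C)(C)C)CCc2ccc(OCOC)cc2)c2ccc(OCOC)cc2)c1O | intermediate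
19 | 1-{3-[(1R,2E,5R)-5-[(tert-butyldimethylsilyl)oxy]-1,7-bis[4-(methoxymethoxy)phenyl]hept-2-en-1-yl]-2,6-dihydroxy-4-(methoxymethoxy)phenyl}ethan-1-one | CC(=O)c1c(O)cc(OCOC)c([C@H](/C=C/C[C@H](O[Si](C)(C)C(C)(C)C)CCc2ccc(OCOC)cc2)c2ccc(OCOC)cc2)c1O | intermediate
20 | 1-{3-[(1R,2E,5R)-5-[(tert-butyldimethylsilyl)oxy]-1,7-bis[4-(methoxymethoxy)phenyl]hept-2-en-1-yl]-2-hydroxy-6-methoxy-4-(methoxymethoxy)phenyl}ethan-1-one | CC(=O)c1c(OC)cc(OCOC)c([C@H](/C=C/C[C@H](O[Si](C)(C)C(C)(C)C)CCc2ccc(OCOC)cc2)c2ccc(OCOC)cc2)c1O | intermediate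
21 | benzaldehyde | O=Cc1ccccc1 | starting material
22 | (2E)-1-{3-[(1R,2E,5R)-5-[(tert-butyldimethylsilyl)oxy]-1,7-bis[4-(methoxymethoxy)phenyl]hept-2-en-1-yl]-2-hydroxy-6-methoxy-4-(methoxymethoxy)phenyl}-3-phenylprop-2-en-1-one | COc1cc(OCOC)c([C@H](/C=C/C[C@H](O[Si](C)(C)C(C)(C)C)CCc2ccc(OCOC)cc2)c2ccc(OCOC)cc2)c(O)c1C(=O)/C=C/c1ccccc1 | intermediate
23 | (2E)-1-{2,4-dihydroxy-3-[(1R,2E,5R)-5-hydroxy-1,7-bis(4-hydroxyphenyl)hept-2-en-1-yl]-6-methoxyphenyl}-3-phenylprop-2-en-1-one | COc1cc(O)c([C@H](/C=C/C[C@H](O)CCc2ccc(O)cc2)c2ccc(O)cc2)c(O)c1C(=O)/C=C/c1ccccc1 | target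

## Step count and least certain steps

Total: 16 steps. Longest linear sequence: 13 steps (steps 1–5, 8, 9, 11–16).

**Step 12 (key step).** The lactone may open incompletely, because the magnesium 4-oxidopyrone is a vinylogous carboxylate and a poor electrophile. Methoxide may also cleave the side-chain β-diketone by retro-Claisen reaction before ring A closes. Fallback, from 11 back to 18 without a lactone: one ester of 11 is hydrolysed with KOH (1.0 equiv) in MeOH/THF at 0 °C to the half-ester 2-[(1S,2E,5R)-Hp]-3-methoxy-3-oxopropanoic acid F1. F1 is converted with 1-chloro-N,N,2-trimethylprop-1-en-1-amine into methyl 3-chloro-3-oxo-2-[(1S,2E,5R)-Hp]propanoate F2. F2 acylates the terminal carbon of diene 14 (CH2Cl2, −78 °C to rt, aqueous work-up) to give the open-chain triketo ester 17 as an isolable enol mixture. Brief treatment of 17 with Mg(OMe)2 in MeOH then closes ring A to 18. Both operations are known reaction types (terminal C-acylation of 1,3-bis(silyl enol ethers) by acid chlorides; Claisen cyclisation of 3,5,7-trioxo esters).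

**Step 8.** Insertion of the hindered, electron-rich benzylidenemalonate into the alkenyl–rhodium bond may be slow, so that protodeboronation of 6 and hydroxide-induced retro-Knoevenagel cleavage of 10 compete. The two geminal esters also offer the catalyst no single binding mode, which may lower the facial discrimination. Fallback, from 8, 9 and 5 back to 11, by asymmetric allylic alkylation and cross-metathesis: aldehyde 8 and CH2=CHMgBr give racemic 1-[4-(methoxymethoxy)phenyl]prop-2-en-1-ol F3. Methyl chloroformate and pyridine convert it into methyl 1-[4-(methoxymethoxy)phenyl]prop-2-en-1-yl carbonate F4. Molybdenum-catalysed asymmetric allylic alkylation of F4 with the sodium salt of 9 (Mo(CO)3(C7H8), the enantiomer of the trans-cyclohexane-1,2-diamine bis(picolinamide) ligand that delivers the 1S product, THF, 60 °C) gives the branched dimethyl 2-[(1S)-1-[4-(methoxymethoxy)phenyl]prop-2-en-1-yl]malonate F5. Cross-metathesis of F5 with alkene 5 (second-generation Grubbs catalyst RuCl2(=CHPh)(PCy3)(H2IMes), CH2Cl2, 40 °C) gives 11; steps 4 and 5 then end at 5 and boronate 6 is not needed.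

**Step 11.** Diene 14 is ambident: it may attack through its internal carbon or close the ring through carbon instead of oxygen. The α-branched malonyl dichloride 15 may also lose HCl to a ketene that oligomerises. Fallback, from 15 back to 16 in two stages: 15 is condensed with the simple enol ether 2-(trimethylsiloxy)propene (2.5 equiv, CH2Cl2, −78 °C to rt; the excess traps HCl) to give 3-[(1R,2E,5R)-Hp]-4-hydroxy-6-methyl-2H-pyran-2-one F6. The dianion of F6 (LiN(i-Pr)2, 2.2 equiv, THF, −78 °C) is acylated at the 6-methyl carbon with N-methoxy-N-methylacetamide to give 16.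

**Step 13.** Alkylation may spread over the 4'- and 6'-oxygens and go on to bis-ethers, because the para oxygen, although the most acidic, lies next to the bulky C7 substituent. Fallback, from 16 back to 19, which distinguishes the oxygens by their origin instead of by their acidity: the pyrone hydroxyl of 16 is capped first (MOMCl, i-Pr2NEt, CH2Cl2, 0 °C) to give 3-[(1R,2E,5R)-Hp]-4-(methoxymethoxy)-6-(2-oxopropyl)-2H-pyran-2-one F7. The base-induced carbocyclisation of this 4-alkoxy-2-pyrone (NaOMe or Mg(OMe)2, MeOH, reflux) then delivers 19 directly with the para oxygen already protected.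

**Step 14.** Methylation may occur at the 2'-oxygen or at both ortho oxygens if the hydrogen bond to the acetyl group switches between them. Fallback, from 19 to 23, sorting the two oxygens with a bulky silyl group instead of a small alkylating agent:
- TBDPSCl and imidazole in DMF should silylate only the open 6'-oxygen, giving 1-{6-[(tert-butyldiphenylsilyl)oxy]-3-[(1R,2E,5R)-Hp]-2-hydroxy-4-(methoxymethoxy)phenyl}ethan-1-one F8.
- NaH and MOMCl in DMF cap the 2'-hydroxyl, giving 1-{6-[(tert-butyldiphenylsilyl)oxy]-3-[(1R,2E,5R)-Hp]-2,4-bis(methoxymethoxy)phenyl}ethan-1-one F9.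
- n-Bu4NF buffered with AcOH at 0 °C removes the aryl silyl ether, giving 1-{3-[(1R,2E,5R)-Hp]-6-hydroxy-2,4-bis(methoxymethoxy)phenyl}ethan-1-one F10. Loss of the alkyl silyl ether here would do no harm.
- MeI and K2CO3 in acetone give 1-{3-[(1R,2E,5R)-Hp]-6-methoxy-2,4-bis(methoxymethoxy)phenyl}ethan-1-one F11.
- Condensation with 21 (KOH, EtOH) gives (2E)-1-{3-[(1R,2E,5R)-Hp]-6-methoxy-2,4-bis(methoxymethoxy)phenyl}-3-phenylprop-2-en-1-one F12, and the acid treatment of step 16 gives 23.

## Further compounds

F1 | step 12 | 2-[(1S,2E,5R)-5-[(tert-butyldimethylsilyl)oxy]-1,7-bis[4-(methoxymethoxy)phenyl]hept-2-en-1-yl]-3-methoxy-3-oxopropanoic acid (both C2 epimers) | COC(=O)C(C(O)=O)[C@H](/C=C/C[C@H](O[Si](C)(C)C(C)(C)C)CCc1ccc(OCOC)cc1)c1ccc(OCOC)cc1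
F2 | step 12 | methyl 3-chloro-3-oxo-2-[(1S,2E,5R)-5-[(tert-butyldimethylsilyl)oxy]-1,7-bis[4-(methoxymethoxy)phenyl]hept-2-en-1-yl]propanoate (both C2 epimers) | COC(=O)C(C(Cl)=O)[C@H](/C=C/C[C@H](O[Si](C)(C)C(C)(C)C)CCc1ccc(OCOC)cc1)c1ccc(OCOC)cc1
F3 | step 8 | 1-[4-(methoxymethoxy)phenyl]prop-2-en-1-ol (racemic) | C=CC(O)c1ccc(OCOC)cc1
F4 | step 8 | methyl 1-[4-(methoxymethoxy)phenyl]prop-2-en-1-yl carbonate (racemic) | C=CC(OC(=O)OC)c1ccc(OCOC)cc1
F5 | step 8 | dimethyl 2-[(1S)-1-[4-(methoxymethoxy)phenyl]prop-2-en-1-yl]malonate | COC(=O)C(C(=O)OC)[C@H](C=C)c1ccc(OCOC)cc1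
F6 | step 11 | 3-[(1R,2E,5R)-5-[(tert-butyldimethylsilyl)oxy]-1,7-bis[4-(methoxymethoxy)phenyl]hept-2-en-1-yl]-4-hydroxy-6-methyl-2H-pyran-2-one | CC1=CC(O)=C([C@H](/C=C/C[C@H](O[Si](C)(C)C(C)(C)C)CCc2ccc(OCOC)cc2)c2ccc(OCOC)cc2)C(=O)O1
F7 | step 13 | 3-[(1R,2E,5R)-5-[(tert-butyldimethylsilyl)oxy]-1,7-bis[4-(methoxymethoxy)phenyl]hept-2-en-1-yl]-4-(methoxymethoxy)-6-(2-oxopropyl)-2H-pyran-2-one | CC(=O)CC1=CC(OCOC)=C([C@H](/C=C/C[C@H](O[Si](C)(C)C(C)(C)C)CCc2ccc(OCOC)cc2)c2ccc(OCOC)cc2)C(=O)O1
F8 | step 14 | 1-{6-[(tert-butyldiphenylsilyl)oxy]-3-[(1R,2E,5R)-5-[(tert-butyldimethylsilyl)oxy]-1,7-bis[4-(methoxymethoxy)phenyl]hept-2-en-1-yl]-2-hydroxy-4-(methoxymethoxy)phenyl}ethan-1-one | CC(=O)c1c(O[Si](c2ccccc2)(c2ccccc2)C(C)(C)C)cc(OCOC)c([C@H](/C=C/C[C@H](O[Si](C)(C)C(C)(C)C)CCc2ccc(OCOC)cc2)c2ccc(OCOC)cc2)c1O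
F9 | step 14 | 1-{6-[(tert-butyldiphenylsilyl)oxy]-3-[(1R,2E,5R)-5-[(tert-butyldimethylsilyl)oxy]-1,7-bis[4-(methoxymethoxy)phenyl]hept-2-en-1-yl]-2,4-bis(methoxymethoxy)phenyl}ethan-1-one | CC(=O)c1c(O[Si](c2ccccc2)(c2ccccc2)C(C)(C)C)cc(OCOC)c([C@H](/C=C/C[C@H](O[Si](C)(C)C(C)(C)C)CCc2ccc(OCOC)cc2)c2ccc(OCOC)cc2)c1OCOC
F10 | step 14 | 1-{3-[(1R,2E,5R)-5-[(tert-butyldimethylsilyl)oxy]-1,7-bis[4-(methoxymethoxy)phenyl]hept-2-en-1-yl]-6-hydroxy-2,4-bis(methoxymethoxy)phenyl}ethan-1-one | CC(=O)c1c(O)cc(OCOC)c([C@H](/C=C/C[C@H](O[Si](C)(C)C(C)(C)C)CCc2ccc(OCOC)cc2)c2ccc(OCOC)cc2)c1OCOC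
F11 | step 14 | 1-{3-[(1R,2E,5R)-5-[(tert-butyldimethylsilyl)oxy]-1,7-bis[4-(methoxymethoxy)phenyl]hept-2-en-1-yl]-6-methoxy-2,4-bis(methoxymethoxy)phenyl}ethan-1-one | CC(=O)c1c(OC)cc(OCOC)c([C@H](/C=C/C[C@H](O[Si](C)(C)C(C)(C)C)CCc2ccc(OCOC)cc2)c2ccc(OCOC)cc2)c1OCOC
F12 | step 14 | (2E)-1-{3-[(1R,2E,5R)-5-[(tert-butyldimethylsilyl)oxy]-1,7-bis[4-(methoxymethoxy)phenyl]hept-2-en-1-yl]-6-methoxy-2,4-bis(methoxymethoxy)phenyl}-3-phenylprop-2-en-1-one | COc1cc(OCOC)c([C@H](/C=C/C[C@H](O[Si](C)(C)C(C)(C)C)CCc2ccc(OCOC)cc2)c2ccc(OCOC)cc2)c(OCOC)c1C(=O)/C=C/c1ccccc1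
A1 | alternative 1 | 2-[(1R,2E,5R)-Hp']-5-methoxy-3-[(triisopropylsilyl)oxy]phenol | COc1cc(O)c([C@H](/C=C/C[C@H](O[Si](C)(C)C(C)(C)C)CCc2ccc(O[Si](C)(C)C(C)(C)C)cc2)c2ccc(O[Si](C)(C)C(C)(C)C)cc2)c(O[Si](C(C)C)(C(C)C)C(C)C)c1
A2 | alternative 1 | 4-[(1S,2E,5R)-Hp']-3-[(triisopropylsilyl)oxy]cyclobut-2-en-1-one (ring C4 epimers) | O=C1C=C(O[Si](C(C)C)(C(C)C)C(C)C)C1[C@H](/C=C/C[C@H](O[Si](C)(C)C(C)(C)C)CCc1ccc(O[Si](C)(C)C(C)(C)C)cc1)c1ccc(O[Si](C)(C)C(C)(C)C)cc1
A3 | alternative 1 | methoxyacetylene (methoxyethyne) | COC#C
A4 | alternative 2 | 1-{3-[(1R,2E,5R)-Hp']-2,4-dihydroxy-6-methoxyphenyl}ethan-1-one | CC(=O)c1c(OC)cc(O)c([C@H](/C=C/C[C@H](O[Si](C)(C)C(C)(C)C)CCc2ccc(O[Si](C)(C)C(C)(C)C)cc2)c2ccc(O[Si](C)(C)C(C)(C)C)cc2)c1O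
A5 | alternative 2 | 1-methoxy-2-[(1R,2E,5R)-Hp']-1,3-bis(trimethylsiloxy)buta-1,3-diene (ketene acetal geometry not defined) | COC(O[Si](C)(C)C)=C([C@H](/C=C/C[C@H](O[Si](C)(C)C(C)(C)C)CCc1ccc(O[Si](C)(C)C(C)(C)C)cc1)c1ccc(O[Si](C)(C)C(C)(C)C)cc1)C(=C)O[Si](C)(C)C
A6 | alternative 2 | 4-methoxybut-3-yn-2-one | CC(=O)C#COC
A7 | alternative 3 | 2-[(1R,2E,5R)-5-[(tert-butyldimethylsilyl)oxy]-1,7-bis[4-(methoxymethoxy)phenyl]hept-2-en-1-yl]-5-methoxybenzene-1,3-diol | COc1cc(O)c([C@H](/C=C/C[C@H](O[Si](C)(C)C(C)(C)C)CCc2ccc(OCOC)cc2)c2ccc(OCOC)cc2)c(O)c1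
A8 | alternative 3 | 6-[(2R,3E,6R)-6-[(tert-butyldimethylsilyl)oxy]-2,8-bis[4-(methoxymethoxy)phenyl]oct-3-en-1-yl]-4-methoxy-2H-pyran-2-one | COC1=CC(=O)OC(C[C@H](/C=C/C[C@H](O[Si](C)(C)C(C)(C)C)CCc2ccc(OCOC)cc2)c2ccc(OCOC)cc2)=C1
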